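Two runs of one catalytic reaction ended nearly level, although Tuesday's flask ran cooler than Friday's, at 30 °C against 35 °C, with 0.50 equiv of second substrate against 1 equiv: the last target readings were 9.4 % and 9.8 %, apart by less than the scatter of 1 percentage point.

the same everywhere: starting material 0.071 M; free catalyst 0.05 mol%; added ligand 19 µM
- Friday's: second substrate 1 equiv; temperature 35 °C; the very flask that is asked about, followed so far
- Tuesday's: second substrate 0.50 equiv; temperature 30 °C; run made earlier
- flask: second substrate 1.00 equiv; temperature 35 °C; time 8.0 min

| run | time / min | target / % | starting material / % |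
|---|---|---|---|
| Friday's | 0.500 | 0 | 99.4 |
| Friday's | 0.833 | 4.2 | 98.1 |
| Friday's | 1.33 | 4.8 | 93.6 |
| Friday's | 2.50 | 7.2 | 92.1 |
| Friday's | 4.00 | 6.6 | 90.5 |
| Friday's | 6.00 | 9.8 | 88.5 |
| Tuesday's | 0.667 | 0.9 | 97.9 |
| Tuesday's | 1.00 | 2.8 | 95.5 |
| Tuesday's | 2.00 | 6.8 | 95.3 |
| Tuesday's | 3.00 | 5.9 | 94.1 |
| Tuesday's | 5.00 | 9.8 | 91.1 |
| Tuesday's | 8.00 | 9.4 | 90.0 |

(readings scatter by 1 percentage point)

- eta: at 8.0 min raise the temperature by 10 K, then wait 4.0 min
- alpha: at 8.0 min take out 90 % of the target then present, then wait 4.0 min
- zeta: change nothing and wait 4.0 min more
- epsilon: at 8.0 min add free catalyst, 100 % of the amount charged, then wait 4.0 min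

- what is taken out of target is counted as made
- steps that have been proposed: catalyst intermediate A -> spent catalyst; catalyst intermediate B -> free catalyst + second product; second substrate + free catalyst <-> catalyst intermediate B; starting material + free catalyst <-> catalyst intermediate A; free catalyst <-> dormant form; catalyst intermediate A -> free catalyst + target; free catalyst + added ligand <-> idle complex
- additions bring no volume worth counting

- target, in percent of the starting material first charged, at 8.0 min
- which option adds most target ("none" when 2 percentage points or less is all one gets) (eta / alpha / zeta / epsilon / none)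
- target present, with what was taken out counted in, in percent of the starting material first charged, after alpha
- target present, with what was taken out counted in, in percent of the starting material first charged, after epsilon

Friday's last reading still showed 88.5 % of the starting material, so shortage of it had not stopped that flask. I therefore divided that run's last target reading by the loading, which gave 196 turnovers per catalyst charged. Held flat up to 8.0 min, this meant 9.80 % there, since Tuesday's target readings went from 9.8 % to 9.4 % over its last two times and showed no rise. That flatness made me expect less than 2 points from waiting. Taking target out looked no better, as none of the proposed steps consumes target. Tuesday's level, reached at 30 °C but also with 0.50 equiv of second substrate, suggested that heating by 10 K would move little.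

Fresh catalyst was different. I expected it to repeat Friday's first 4.00 min, reading 6.6 %, which made 16.4 % after epsilon.

The weak link was leaning on single readings. Target and the loss of starting material measure one thing twice, so I averaged the four end values to 10.2 %. From this came the turnover budget, the target made per catalyst charged by the end of these runs (a turnover number as read so far), 203. The same averaging of Friday's two values at 4.00 min gave a burst of 8.05 %. I committed to 10.2 % at 8.0 min and 18.2 % after epsilon.

The forecast gave 10.5 % and 19 % after epsilon, slightly above my figures, gave 11 % after alpha, and chose epsilon, reading the runs as “a catalyst that dies after a fixed number of turnovers”.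

The flask gave 10.4 %, 11.0 % after alpha and 19.3 % after epsilon; epsilon added 8.9 points, against 0.98 points for eta.

    catalyst intermediate A → spent catalyst (k = 1.70 min⁻¹, Ea = 79.0 kJ mol⁻¹)
    catalyst intermediate B → free catalyst + second product (k = 130 min⁻¹, Ea = 68.0 kJ mol⁻¹)
    second substrate + free catalyst ⇌ catalyst intermediate B (K = 2400 L mol⁻¹, k = 6900 L mol⁻¹ min⁻¹, Ea = 37.0 kJ mol⁻¹, ΔH = −57.0 kJ mol⁻¹)
    starting material + free catalyst ⇌ catalyst intermediate A (K = 110 L mol⁻¹, k = 12000 L mol⁻¹ min⁻¹, Ea = 50.0 kJ mol⁻¹, ΔH = −47.0 kJ mol⁻¹)
    free catalyst ⇌ dormant form (K = 14.0, k = 0.510 min⁻¹, Ea = 92.0 kJ mol⁻¹, ΔH = −13.0 kJ mol⁻¹)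
    catalyst intermediate A → free catalyst + target (k = 440 min⁻¹, Ea = 76.0 kJ mol⁻¹)
    free catalyst + added ligand ⇌ idle complex, settled at all times (K = 1.10 × 10⁵ L mol⁻¹, ΔH = −24.0 kJ mol⁻¹)
    (constants at 35 °C)

In Friday's flask, catalyst intermediate A yielded target and spent catalyst side by side: spent catalyst stood at 23.2 % of the catalyst charged by 0.800 min and 80.6 % by 8.00 min, with dormant form at 13.4 %. That is 259 turnovers per catalyst spent at that time. My budget of 203 gave 10.2 % here and 24.4 % for a neighbour flask, like this one but loaded at 0.12 mol%, which reached 24.7 % at the same time. At 80.0 min, Friday's flask held 98.1 % of the catalyst charged as spent catalyst, and target stood at 12.7 %.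

The earlier runs and the new flask are calculated from invented constants, noise included.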